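Two questions stand between the charge and the order asked for, and you should take them in this sequence.

starting material 20 mM; second substrate 0.500 equiv; free catalyst 0.49 mol%; impurity 66 µM

    starting material + free catalyst ⇌ catalyst intermediate A (K1 = 46 M⁻¹, k1 = 156 M⁻¹ s⁻¹)
    catalyst intermediate A → free catalyst + target (k2 = 1.74 s⁻¹)
    second substrate + free catalyst ⇌ catalyst intermediate B (K3 = 264 M⁻¹, k3 = 55.3 M⁻¹ s⁻¹)
    catalyst intermediate B → free catalyst + second product (k4 = 0.608 s⁻¹)
    free catalyst + impurity → spent catalyst (k5 = 73300 M⁻¹ s⁻¹)

- apparent order in free catalyst when 5.0% of the starting material are converted (percent change of the rate of making target for one percent more free catalyst charged)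

First, which charge is smaller in step 5, catalyst or impurity? The catalyst charged is 98.0 µM against 66 µM of impurity, so the impurity is the limiting reagent of that step, and the two are consumed one for one. That can leave 32.0 µM of working catalyst. Now define the leverage, the catalyst charged divided by the charge minus the impurity: 3.06. Extra catalyst meets an impurity that is already matched, so one percent more charge means 3.06 percent more working catalyst.

Second, does step 5 finish before 1.11 min, the moment asked about? Take a slow case, in which the impurity meets only the free share of the working catalyst. Steady balances give 0.608 of catalyst intermediate A and 0.676 of catalyst intermediate B per free catalyst. The free share is therefore 43.8%, or 14.0 µM. At that level the impurity has a lifetime of 0.974 s, far shorter than the time to the moment asked about.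

Those two balances contain the substrates but no catalyst concentration. At 5.0% conversion, then, the split should barely move with the charge, and the rate of making target should follow the working catalyst to first order. I therefore commit to an order equal to the leverage, 3.06.

The forecast gives 3.06, holding that "The rate therefore scales with charge minus impurity".

The simulation gives 3.1.

In this flask, spent catalyst stands at 67.3% of the catalyst charged at 1.50 min, matching the ratio of impurity to catalyst, 67.3%. Now use the leverage on a second flask, the same charge with step 5 taken away. The leverage there becomes the charge over itself, so you expect first order, and the simulated run gives 1.0. With step 5 taken away, the working catalyst should rise by the factor 3.06, and the rate at 5.0% conversion in that run stands at 3.06 times the actual one.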